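## Retrosynthetic overview

1. Last bond: the aryl–O–CH2 ether (Mitsunobu), giving 7-hydroxy-8-methoxycoumarin and an (E)-allylic alcohol that already carries the finished hydroxy-lactone.
2. The (E)-C(Me)=CH–CH2OH unit comes from a terminal alkyne by syn-methylalumination and trapping with formaldehyde, so the alkene geometry is set by a stereospecific addition.
3. The γ-lactone comes from a homopropargylic alcohol cyclising onto a lactate-derived dioxolanone; its carbinol C–C bond is the key fragment union, a catalyst-controlled addition of an allenylboronate to the dioxolanone aldehyde (sets lactone C5).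
4. The quaternary carbinol (lactone C3) comes from (S)-lactic acid by Seebach alkylation with allyl bromide, then ozonolysis to the aldehyde.
5. Ring order: temporary dioxolanone, then the γ-lactone; the coumarin pyranone is closed separately from 2-methoxyresorcinol (formylation, Wittig–lactonisation); the two halves are joined last.

Assumption: 2-methoxyresorcinol, allenylboronic acid pinacol ester and (S)-TRIP are taken as catalogue items; numbered coupling partners stand on the Reactants line, unnumbered atom-delivering reagents on the "Reagents that add atoms" line.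

## Route

Step 1
Reactants: 1 (S)-lactic acid
Product: 2 (2S,5S)-2-tert-butyl-5-methyl-1,3-dioxolan-4-one
Conditions: pivalaldehyde, cat. TsOH·H2O, cat. H2SO4, pentane, reflux (Dean–Stark); recryst. Et2O/pentane, −78 °C
Reagents that add atoms: pivalaldehyde, CC(C)(C)C=O
Why: Acid-catalysed acetalisation (Seebach dioxolanone formation) with water removal gives mainly the cis acetal, whose new C2 centre (S) is relayed from the lactate centre and enriched to about 96:4 by crystallisation.

Step 2
Reactants: 2 (2S,5S)-2-tert-butyl-5-methyl-1,3-dioxolan-4-one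
Product: 4 (2S,5R)-2-tert-butyl-5-methyl-5-(prop-2-en-1-yl)-1,3-dioxolan-4-one, via lithium enolate 3 (not isolated)
Conditions: LiN(iPr)2, THF, −78 °C; then allyl bromide, −78 → −30 °C
Reagents that add atoms: allyl bromide, C=CCBr
Why: Seebach self-regeneration of stereocentres: the planar enolate is alkylated anti to the tert-butyl group, so the quaternary centre (5R here, the future lactone C3 with R configuration) is set with overall retention.

Step 3
Reactants: 4 (2S,5R)-2-tert-butyl-5-methyl-5-(prop-2-en-1-yl)-1,3-dioxolan-4-one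
Product: 6 2-[(2S,4R)-2-tert-butyl-4-methyl-5-oxo-1,3-dioxolan-4-yl]acetaldehyde, via ozonide 5 (not isolated)
Conditions: O3, CH2Cl2, −78 °C; then Me2S, −78 °C → rt
Reagents that add atoms: ozone, [O-][O+]=O
Why: Ozonolysis with reductive work-up cleaves only the terminal alkene and leaves the acetal and the quaternary centre untouched.

Step 4
Reactants: 6 2-[(2S,4R)-2-tert-butyl-4-methyl-5-oxo-1,3-dioxolan-4-yl]acetaldehyde; 7 allenylboronic acid pinacol ester
Product: 9 (2S,5R)-2-tert-butyl-5-[(2S)-2-hydroxypent-4-yn-1-yl]-5-methyl-1,3-dioxolan-4-one, via borate ester 8 (not isolated)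
Conditions: (S)-TRIP [(S)-3,3′-bis(2,4,6-triisopropylphenyl)-1,1′-binaphthyl-2,2′-diyl hydrogen phosphate] (10 mol%), 4 Å MS, toluene, −20 °C, 72 h; aq. NaHCO3 work-up
Reagents that add atoms: none
Why: Chiral phosphoric acid-catalysed allenylboration (carbonyl propargylation, the alkyne counterpart of carbonyl allylation) through a closed six-membered SE2′ transition state joins the two fragments, the (S)-catalyst being the antipode expected to direct attack to the aldehyde Si face and so set the (S)-carbinol; any minor epimer is removed after step 5.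

Step 5
Reactants: 9 (2S,5R)-2-tert-butyl-5-[(2S)-2-hydroxypent-4-yn-1-yl]-5-methyl-1,3-dioxolan-4-one
Product: 10 (3R,5S)-3-hydroxy-3-methyl-5-(prop-2-yn-1-yl)oxolan-2-one
Conditions: TsOH·H2O (10 mol%), toluene, 50 °C; SiO2 chromatography
Reagents that add atoms: none
Why: Acid-catalysed intramolecular transesterification (5-exo lactonisation) of the γ-hydroxyl onto the dioxolanone carbonyl expels pivalaldehyde without touching either stereocentre, giving the lactone with 3-OH cis to the C5 side chain, whose C5 epimer separates on silica.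

Step 6
Reactants: 10 (3R,5S)-3-hydroxy-3-methyl-5-(prop-2-yn-1-yl)oxolan-2-one
Product: 12 (3R,5S)-3-hydroxy-5-[(2E)-4-hydroxy-2-methylbut-2-en-1-yl]-3-methyloxolan-2-one, via alkenylalane 11 (not isolated)
Conditions: Me3Al (4 equiv), Cp2ZrCl2 (0.5 equiv), CH2Cl2, 0 °C → rt; then (CH2O)n, THF, 0 °C → rt; aq. KNaC4H4O6 work-up
Reagents that add atoms: trimethylaluminium, C[Al](C)C; paraformaldehyde (as formaldehyde), C=O
Why: Negishi zirconium-catalysed syn-methylalumination puts methyl on the internal and aluminium on the terminal alkyne carbon, and hydroxymethylation of the alkenylalane with retention gives the (E)-allylic alcohol, the lactone being expected to be inert to Me3Al at or below room temperature and no alkyllithium being used.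

Step 7
Reactants: 13 2-methoxybenzene-1,3-diol (2-methoxyresorcinol)
Product: 15 2,4-dihydroxy-3-methoxybenzaldehyde, via iminium salt 14 (not isolated)
Conditions: POCl3, DMF, MeCN, 0 °C → rt; then H2O, 50 °C
Reagents that add atoms: N,N-dimethylformamide, CN(C)C=O; water, O
Why: Vilsmeier–Haack formylation occurs at the position ortho to one hydroxyl and para to the other, and the two such positions are equivalent by symmetry.

Step 8
Reactants: 15 2,4-dihydroxy-3-methoxybenzaldehyde
Product: 17 7-hydroxy-8-methoxy-2H-chromen-2-one, via cinnamate ester 16 (not isolated)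
Conditions: Ph3P=CHCO2Et, PhNEt2, reflux (about 215 °C), 3 h
Reagents that add atoms: ethyl (triphenylphosphoranylidene)acetate, CCOC(=O)C=P(c1ccccc1)(c1ccccc1)c1ccccc1
Why: Wittig olefination gives the (E)-cinnamate, which at this temperature isomerises and lactonises onto the ortho-hydroxyl to close the pyranone ring of the coumarin.

Step 9
Reactants: 12 (3R,5S)-3-hydroxy-5-[(2E)-4-hydroxy-2-methylbut-2-en-1-yl]-3-methyloxolan-2-one; 17 7-hydroxy-8-methoxy-2H-chromen-2-one
Product: 18 7-{[(2E)-4-[(2S,4R)-4-hydroxy-4-methyl-5-oxooxolan-2-yl]-3-methylbut-2-en-1-yl]oxy}-8-methoxy-2H-chromen-2-one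
Conditions: PPh3, DIAD, THF, 0 °C → rt
Reagents that add atoms: none
Why: Mitsunobu etherification of the primary allylic alcohol by the acidic 7-hydroxycoumarin (pKa about 7.5) is an SN2 reaction at CH2, so the alkene geometry and both stereocentres are preserved and the tertiary hydroxyl does not react.

## Compound list

1 | (S)-lactic acid | C[C@H](O)C(=O)O | starting material
2 | (2S,5S)-2-tert-butyl-5-methyl-1,3-dioxolan-4-one (cis) | C[C@@H]1O[C@H](C(C)(C)C)OC1=O | intermediate
3 | lithium (2S)-2-tert-butyl-5-methyl-1,3-dioxol-4-olate (lithium enolate, not isolated) | CC1=C([O-])O[C@@H](C(C)(C)C)O1.[Li+] | intermediate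
4 | (2S,5R)-2-tert-butyl-5-methyl-5-(prop-2-en-1-yl)-1,3-dioxolan-4-one | C[C@]1(CC=C)O[C@H](C(C)(C)C)OC1=O | intermediate
5 | (2S,5R)-2-tert-butyl-5-methyl-5-(1,2,4-trioxolan-3-ylmethyl)-1,3-dioxolan-4-one (ozonide, both epimers at the trioxolane carbon, not isolated) | C[C@]1(CC2OCOO2)O[C@H](C(C)(C)C)OC1=O | intermediate
6 | 2-[(2S,4R)-2-tert-butyl-4-methyl-5-oxo-1,3-dioxolan-4-yl]acetaldehyde | C[C@]1(CC=O)O[C@H](C(C)(C)C)OC1=O | intermediate
7 | allenylboronic acid pinacol ester (4,4,5,5-tetramethyl-2-(propa-1,2-dien-1-yl)-1,3,2-dioxaborolane) | C=C=CB1OC(C)(C)C(C)(C)O1 | starting material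
8 | (2S)-1-[(2S,4R)-2-tert-butyl-4-methyl-5-oxo-1,3-dioxolan-4-yl]pent-4-yn-2-yl pinacol borate (borate ester, not isolated) | C[C@]1(C[C@@H](OB2OC(C)(C)C(C)(C)O2)CC#C)O[C@H](C(C)(C)C)OC1=O | intermediate
9 | (2S,5R)-2-tert-butyl-5-[(2S)-2-hydroxypent-4-yn-1-yl]-5-methyl-1,3-dioxolan-4-one | C[C@]1(C[C@@H](O)CC#C)O[C@H](C(C)(C)C)OC1=O | intermediate
10 | (3R,5S)-3-hydroxy-3-methyl-5-(prop-2-yn-1-yl)oxolan-2-one | C#CC[C@H]1C[C@@](C)(O)C(=O)O1 | intermediate
11 | (E)-alkenyldimethylalane of 10 with the tertiary oxygen as its dimethylaluminium alkoxide (methyl cis to aluminium, not isolated) | C/C(=C\[Al](C)C)C[C@H]1C[C@@](C)(O[Al](C)C)C(=O)O1 | intermediate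
12 | (3R,5S)-3-hydroxy-5-[(2E)-4-hydroxy-2-methylbut-2-en-1-yl]-3-methyloxolan-2-one | C/C(=C\CO)C[C@H]1C[C@@](C)(O)C(=O)O1 | intermediate
13 | 2-methoxybenzene-1,3-diol | COc1c(O)cccc1O | starting material
14 | N-[(2,4-dihydroxy-3-methoxyphenyl)methylidene]-N-methylmethanaminium chloride (iminium salt, not isolated) | COc1c(O)ccc(C=[N+](C)C)c1O.[Cl-] | intermediate
15 | 2,4-dihydroxy-3-methoxybenzaldehyde | COc1c(O)ccc(C=O)c1O | intermediate
16 | ethyl (2E)-3-(2,4-dihydroxy-3-methoxyphenyl)prop-2-enoate (cinnamate ester, not isolated) | CCOC(=O)/C=C/c1ccc(O)c(OC)c1O | intermediate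
17 | 7-hydroxy-8-methoxy-2H-chromen-2-one | COc1c(O)ccc2ccc(=O)oc12 | intermediate
18 | 7-{[(2E)-4-[(2S,4R)-4-hydroxy-4-methyl-5-oxooxolan-2-yl]-3-methylbut-2-en-1-yl]oxy}-8-methoxy-2H-chromen-2-one (CNP0356189.1) | COc1c(OC/C=C(\C)C[C@H]2C[C@@](C)(O)C(=O)O2)ccc2ccc(=O)oc12 | target

## Step count and risks

Total steps: 9. Longest linear sequence: 7 (steps 1–6, then 9); the coumarin arm is 2 steps (7–8).

The three steps most likely to fail:

Step 4. Facial selectivity of the phosphoric acid-catalysed propargylation may be only moderate for this α-unbranched aliphatic aldehyde, or mismatched with the resident centre. The fallback sets out from 4 and replaces steps 3 and 4 by making the alkyne–CH2 bond through epoxide opening. Epoxidation of 4 (mCPBA, NaHCO3, CH2Cl2) gives both oxirane epimers, (2S,5R)-2-tert-butyl-5-methyl-5-{[(2R)-oxiran-2-yl]methyl}-1,3-dioxolan-4-one F1 and (2S,5R)-2-tert-butyl-5-methyl-5-{[(2S)-oxiran-2-yl]methyl}-1,3-dioxolan-4-one F2. Jacobsen hydrolytic kinetic resolution with (R,R)-(salen)Co(OAc) (trivalent cobalt; the antipode that hydrolyses the (2S)-oxirane; H2O 0.55 equiv) converts F2 into (2S,5R)-2-tert-butyl-5-[(2S)-2,3-dihydroxypropyl]-5-methyl-1,3-dioxolan-4-one F3, which is removed, and leaves F1. Opening F1 at its CH2 terminus with LiC≡CSiMe3 and BF3·OEt2 (THF, −78 °C) gives (2S,5R)-2-tert-butyl-5-[(2S)-2-hydroxy-5-(trimethylsilyl)pent-4-yn-1-yl]-5-methyl-1,3-dioxolan-4-one F4. Bu4NF/AcOH removes the silyl group, and the route resumes at 9.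

Step 6. The Lewis-basic hydroxy-lactone may slow the carboalumination, and direct capture of the alkenylalane by paraformaldehyde (without an ate complex) may be low-yielding. The fallback sets out from 10: the same Me3Al/Cp2ZrCl2 carboalumination is quenched with I2 (THF, −30 °C) to give (3R,5S)-3-hydroxy-5-[(2E)-3-iodo-2-methylprop-2-en-1-yl]-3-methyloxolan-2-one F5. Stille cross-coupling of F5 with Bu3SnCH2OH (Pd(PPh3)4, zerovalent palladium, dioxane, 80 °C) then installs the CH2OH carbon with retention and returns to the route at 12.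

Step 9. The Mitsunobu coupling on late-stage material may give some SN2′ or C-alkylated product, or be hard to purify. The fallback sets out from 12: PBr3 (Et2O, −10 °C) converts the primary allylic alcohol into (3R,5S)-5-[(2E)-4-bromo-2-methylbut-2-en-1-yl]-3-hydroxy-3-methyloxolan-2-one F6. Williamson alkylation of 17 with F6 (K2CO3, acetone, reflux) then gives 18 directly.

## Further compounds

F1 | step 4 | (2S,5R)-2-tert-butyl-5-methyl-5-{[(2R)-oxiran-2-yl]methyl}-1,3-dioxolan-4-one | C[C@]1(C[C@@H]2CO2)O[C@H](C(C)(C)C)OC1=O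
F2 | step 4 | (2S,5R)-2-tert-butyl-5-methyl-5-{[(2S)-oxiran-2-yl]methyl}-1,3-dioxolan-4-one | C[C@]1(C[C@H]2CO2)O[C@H](C(C)(C)C)OC1=O
F3 | step 4 | (2S,5R)-2-tert-butyl-5-[(2S)-2,3-dihydroxypropyl]-5-methyl-1,3-dioxolan-4-one | C[C@]1(C[C@H](O)CO)O[C@H](C(C)(C)C)OC1=O
F4 | step 4 | (2S,5R)-2-tert-butyl-5-[(2S)-2-hydroxy-5-(trimethylsilyl)pent-4-yn-1-yl]-5-methyl-1,3-dioxolan-4-one | C[C@]1(C[C@@H](O)CC#C[Si](C)(C)C)O[C@H](C(C)(C)C)OC1=O
F5 | step 6 | (3R,5S)-3-hydroxy-5-[(2E)-3-iodo-2-methylprop-2-en-1-yl]-3-methyloxolan-2-one | C/C(=C\I)C[C@H]1C[C@@](C)(O)C(=O)O1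
F6 | step 9 | (3R,5S)-5-[(2E)-4-bromo-2-methylbut-2-en-1-yl]-3-hydroxy-3-methyloxolan-2-one | C/C(=C\CBr)C[C@H]1C[C@@](C)(O)C(=O)O1
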